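The synthesis rests on disconnecting the C5 methyl group from the ring and delivering it from the C4 oxygen. The key step exploits the tetrasubstituted C5=C6 alkene of a carvone-derived cyclohexene (ring carbons C1–C6), which lies allylic to the C4 tertiary carbinol. A bromomethylsilyl ether on that oxygen closes a five-membered oxasilolane (O, Si, CH2, C5, C4) by radical attack on C5. Hydrogen transfer to C6 then completes an anti addition of CH3 and H, with the methyl syn to the hydroxyl. One operation thus builds the quaternary C5 and the C6 methine. The precursor is the (bromomethyl)dimethylsilyl ether carrying a C12–C14 acetal arm on C5, a silyloxypropyl arm on C6 and isopropenyl on C1.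

Key step: step 11

Numbering: target numbering is used throughout (ring C1–C6 with C1 the alkylidene carbon, C4 the carbinol, C5 the quaternary carbon, C6 the methine; enal C7/C8; propanol arm C9–C11; side chain C12–C23).

Remarks on the chemistry:
- Methyl and hydrogen add anti across C5=C6, the methyl syn to the C4 oxygen and C9 syn to the methyl; this is the (4S,5S,6R) array of the target.
- The tertiary C4 hydroxyl is masked as a triethylsilyl ether while C5 is a ketone and an enol triflate.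
- Fluoride protodesilylation also removes the primary TBS ether, so C11 is afterwards held as a TBDPS ether.
- C8 is kept at the alcohol level during chain assembly and oxidised last.
- Compound 3 is drawn as the carbinol epimer expected from hydride attack anti to the oxirane oxygen, and 8 as the epimer with allyl trans to isopropenyl; either epimer converges in the following step.
- (S)-TRIP, (S)-3,3'-bis(2,4,6-triisopropylphenyl)-1,1'-binaphthyl-2,2'-diyl hydrogen phosphate, is assumed to direct attack to the Si face of 32, as it does with aryl and alkenyl aldehydes; its enantiomer is used if the opposite sense is found.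

Step 1
Reactants: 1 (S)-(+)-carvone
Product: 2 (1S,4S,6S)-1-methyl-4-(prop-1-en-2-yl)-7-oxabicyclo[4.1.0]heptan-2-one
Conditions: H2O2 (30% aq.), NaOH (cat.), MeOH, 0 °C
Reagents that add atoms: hydrogen peroxide, OO
Why: Weitz–Scheffer nucleophilic epoxidation, in which hydroperoxide adds to the enone β-carbon axially and anti to the pseudo-equatorial isopropenyl group, so the oxirane forms trans to it and defines the future C4 configuration, while the unactivated isopropenyl alkene is untouched.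

Step 2
Reactants: 2 (1S,4S,6S)-1-methyl-4-(prop-1-en-2-yl)-7-oxabicyclo[4.1.0]heptan-2-one
Product: 3 (1S,2R,4S)-1-methyl-4-(prop-1-en-2-yl)cyclohexane-1,2-diol
Conditions: LiAlH4, THF, 0 °C to reflux
Reagents that add atoms: none
Why: Hydride reduction of the ketone followed by SN2 opening of the trisubstituted oxirane at its secondary carbon (C3) leaves the tertiary C4–O bond intact and should give the 1,2-diol, whose secondary carbinol centre is removed in step 3.

Step 3
Reactants: 3 (1S,2R,4S)-1-methyl-4-(prop-1-en-2-yl)cyclohexane-1,2-diol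
Product: 4 (2S,5S)-2-hydroxy-2-methyl-5-(prop-1-en-2-yl)cyclohexan-1-one
Conditions: IBX, EtOAc, 75 °C
Reagents that add atoms: none
Why: IBX oxidation converts the secondary alcohol of a secondary/tertiary 1,2-diol into the ketone without glycol cleavage, giving the α-ketol.

Step 4
Reactants: 4 (2S,5S)-2-hydroxy-2-methyl-5-(prop-1-en-2-yl)cyclohexan-1-one
Product: 5 (2S,5S)-2-methyl-5-(prop-1-en-2-yl)-2-[(triethylsilyl)oxy]cyclohexan-1-one
Conditions: Et3SiOTf, 2,6-lutidine, CH2Cl2, −78 to 0 °C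
Reagents that add atoms: triethylsilyl triflate, CC[Si](CC)(CC)OS(=O)(=O)C(F)(F)F
Why: Silyl triflate silylation masks the hindered tertiary hydroxyl so that the ketone can be enolised, alkylated and triflated without interference from an alkoxide.

Step 5
Reactants: 5 (2S,5S)-2-methyl-5-(prop-1-en-2-yl)-2-[(triethylsilyl)oxy]cyclohexan-1-one; 6 allyl bromide
Product: 8 (2S,5S,6R)-2-methyl-6-(prop-2-en-1-yl)-5-(prop-1-en-2-yl)-2-[(triethylsilyl)oxy]cyclohexan-1-one, via lithium enolate 7 (not isolated)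
Conditions: LiN(iPr)2, THF, −78 °C; then 6, DMPU, −78 to −30 °C
Reagents that add atoms: none
Why: Ketone enolate alkylation: C4 is quaternary, so deprotonation can occur only at C6, and SN2 allylation should take place anti to the neighbouring isopropenyl group, the new C6 centre being erased in step 6.

Step 6
Reactants: 8 (2S,5S,6R)-2-methyl-6-(prop-2-en-1-yl)-5-(prop-1-en-2-yl)-2-[(triethylsilyl)oxy]cyclohexan-1-one
Product: 10 (3R,6S)-6-methyl-2-(prop-2-en-1-yl)-3-(prop-1-en-2-yl)-6-[(triethylsilyl)oxy]cyclohex-1-en-1-yl trifluoromethanesulfonate, via potassium enolate 9 (not isolated)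
Conditions: KN(SiMe3)2, THF, −78 to −40 °C; then PhNTf2, −78 °C to rt
Reagents that add atoms: N-phenylbis(trifluoromethanesulfonimide), O=S(=O)(N(c1ccccc1)S(=O)(=O)C(F)(F)F)C(F)(F)F
Why: O-Sulfonylation of the only enolate that can form gives the tetrasubstituted C5=C6 enol triflate with defined regiochemistry.

Step 7
Reactants: 10 (3R,6S)-6-methyl-2-(prop-2-en-1-yl)-3-(prop-1-en-2-yl)-6-[(triethylsilyl)oxy]cyclohex-1-en-1-yl trifluoromethanesulfonate; 11 2-(2-bromoethyl)-1,3-dioxolane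
Product: 13 2-{2-[(3R,6S)-6-methyl-2-(prop-2-en-1-yl)-3-(prop-1-en-2-yl)-6-[(triethylsilyl)oxy]cyclohex-1-en-1-yl]ethyl}-1,3-dioxolane, via Grignard reagent 12 (not isolated)
Conditions: 11, Mg, THF, 25 °C; then 10, Fe(acac)3 (5 mol%), THF/NMP, −30 to 0 °C
Reagents that add atoms: none
Why: Iron-catalysed cross-coupling of an alkenyl triflate with a primary alkyl Grignard reagent (Kochi–Fürstner type) is fast at low temperature, accepts hindered triflates, acetals and silyl ethers, and places C12–C14 on C5.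

Step 8
Reactants: 13 2-{2-[(3R,6S)-6-methyl-2-(prop-2-en-1-yl)-3-(prop-1-en-2-yl)-6-[(triethylsilyl)oxy]cyclohex-1-en-1-yl]ethyl}-1,3-dioxolane
Product: 15 3-[(3S,6R)-2-[2-(1,3-dioxolan-2-yl)ethyl]-3-methyl-6-(prop-1-en-2-yl)-3-[(triethylsilyl)oxy]cyclohex-1-en-1-yl]propan-1-ol, via alkylborane 14 (not isolated)
Conditions: (Me2CHCHMe)2BH [from BH3·SMe2 and 2-methylbut-2-ene], THF, 0 °C; then NaOH, H2O2, 0 °C to rt
Reagents that add atoms: hydrogen peroxide, OO
Why: Anti-Markovnikov hydroboration–oxidation with a bulky dialkylborane should select the monosubstituted allyl alkene over the 1,1-disubstituted isopropenyl and the tetrasubstituted ring alkene, giving the C11 primary alcohol.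

Step 9
Reactants: 15 3-[(3S,6R)-2-[2-(1,3-dioxolan-2-yl)ethyl]-3-methyl-6-(prop-1-en-2-yl)-3-[(triethylsilyl)oxy]cyclohex-1-en-1-yl]propan-1-ol
Product: 16 (1S,4R)-2-[2-(1,3-dioxolan-2-yl)ethyl]-3-(3-hydroxypropyl)-1-methyl-4-(prop-1-en-2-yl)cyclohex-2-en-1-ol
Conditions: Bu4NF, THF, rt
Reagents that add atoms: none
Why: Fluoride-mediated desilylation frees the tertiary allylic hydroxyl under basic conditions that avoid ionisation of the allylic carbinol.

Step 10
Reactants: 16 (1S,4R)-2-[2-(1,3-dioxolan-2-yl)ethyl]-3-(3-hydroxypropyl)-1-methyl-4-(prop-1-en-2-yl)cyclohex-2-en-1-ol; 17 (bromomethyl)chlorodimethylsilane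
Product: 19 (bromomethyl){[(1S,4R)-3-{3-[(tert-butyldimethylsilyl)oxy]propyl}-2-[2-(1,3-dioxolan-2-yl)ethyl]-1-methyl-4-(prop-1-en-2-yl)cyclohex-2-en-1-yl]oxy}dimethylsilane, via mono-TBS ether 18 (not isolated)
Conditions: t-BuMe2SiCl (1.05 equiv), Et3N, DMAP (cat.), CH2Cl2, 0 °C; then 17, rt
Reagents that add atoms: tert-butyldimethylsilyl chloride, CC(C)(C)[Si](C)(C)Cl
Why: Sequential silylation, in which the bulky chlorosilane reacts only at the primary hydroxyl and the small, reactive chlorodimethylsilane then silylates the tertiary allylic hydroxyl to install the radical tether.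

Step 11
Reactants: 19 (bromomethyl){[(1S,4R)-3-{3-[(tert-butyldimethylsilyl)oxy]propyl}-2-[2-(1,3-dioxolan-2-yl)ethyl]-1-methyl-4-(prop-1-en-2-yl)cyclohex-2-en-1-yl]oxy}dimethylsilane
Product: 20 tert-butyl{3-[(3aR,4R,5S,7aS)-3a-[2-(1,3-dioxolan-2-yl)ethyl]-2,2,7a-trimethyl-5-(prop-1-en-2-yl)octahydro-1,2-benzoxasilol-4-yl]propoxy}dimethylsilane
Conditions: Bu3SnH (1.3 equiv, syringe pump), AIBN (cat.), benzene (0.01 M), 80 °C
Reagents that add atoms: none
Why: Bu3Sn• abstracts bromine from 19, the silylmethyl radical adds to C5 of the ring C5=C6 bond, and the tertiary C6 radical takes hydrogen from Bu3SnH to carry the chain. The closest known reaction type is the Nishiyama–Stork cyclization of (bromomethyl)dimethylsilyl ethers of allylic alcohols, used with protodesilylation as a hydroxyl-directed reductive methylation. The oxasilolane (O, Si, CH2, C5, C4) closes in the 5-exo-trig mode, and the short tether can reach only the oxygen-bearing face, so the new C5–CH2 bond is syn to the C4 oxygen (cis ring fusion), which sets C5. C6 is set by hydrogen transfer anti to the axial C5–CH2Si bond in the chair enforced by the equatorial C1 isopropenyl group (trans to the C4 oxygen), which places C9 equatorial and syn to the future methyl. Regioselectivity (5-exo over 6-endo) rests on ring size alone because both alkene carbons are fully substituted, and closure must outrun direct reduction of the first radical, which the low stannane concentration secures.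

Step 12
Reactants: 20 tert-butyl{3-[(3aR,4R,5S,7aS)-3a-[2-(1,3-dioxolan-2-yl)ethyl]-2,2,7a-trimethyl-5-(prop-1-en-2-yl)octahydro-1,2-benzoxasilol-4-yl]propoxy}dimethylsilane
Product: 21 (1S,2S,3R,4S)-2-[2-(1,3-dioxolan-2-yl)ethyl]-3-(3-hydroxypropyl)-1,2-dimethyl-4-(prop-1-en-2-yl)cyclohexan-1-ol
Conditions: Bu4NF (excess), DMF, 70 °C
Reagents that add atoms: none
Why: Stork-type protodesilylation, in which fluoride opens the strained Si–O bond and the alkoxide-activated pentacoordinate silicon releases the primary carbon for protonation by water without touching the C5 configuration, while the same reagent cleaves the primary TBS ether.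

Step 13
Reactants: 21 (1S,2S,3R,4S)-2-[2-(1,3-dioxolan-2-yl)ethyl]-3-(3-hydroxypropyl)-1,2-dimethyl-4-(prop-1-en-2-yl)cyclohexan-1-ol
Product: 22 (1S,2S,3R,4S)-3-{3-[(tert-butyldiphenylsilyl)oxy]propyl}-2-[2-(1,3-dioxolan-2-yl)ethyl]-1,2-dimethyl-4-(prop-1-en-2-yl)cyclohexan-1-ol
Conditions: t-BuPh2SiCl (1.1 equiv), imidazole, CH2Cl2, 0 °C to rt
Reagents that add atoms: tert-butyldiphenylsilyl chloride, CC(C)(C)[Si](Cl)(c1ccccc1)c1ccccc1
Why: Selective silylation of the primary over the hindered tertiary hydroxyl gives a robust ether and removes the primary alcohol that a ruthenium hydride could dehydrogenate in step 15.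

Step 14
Reactants: 22 (1S,2S,3R,4S)-3-{3-[(tert-butyldiphenylsilyl)oxy]propyl}-2-[2-(1,3-dioxolan-2-yl)ethyl]-1,2-dimethyl-4-(prop-1-en-2-yl)cyclohexan-1-ol
Product: 24 2-[(1S,2R,3S,4S)-2-{3-[(tert-butyldiphenylsilyl)oxy]propyl}-3-[2-(1,3-dioxolan-2-yl)ethyl]-4-hydroxy-3,4-dimethylcyclohexyl]prop-2-enal, via allylic alcohol 23 (not isolated)
Conditions: SeO2 (0.5 equiv), t-BuOOH, CH2Cl2, rt; then MnO2, rt
Reagents that add atoms: tert-butyl hydroperoxide, CC(C)(C)OO
Why: Riley allylic oxidation (ene reaction then 2,3-sigmatropic shift, Sharpless–Umbreit conditions) at the methyl group of the 1,1-disubstituted alkene gives the 2-substituted allyl alcohol, which MnO2 oxidises chemoselectively to the 2-substituted acrolein.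

Step 15
Reactants: 24 2-[(1S,2R,3S,4S)-2-{3-[(tert-butyldiphenylsilyl)oxy]propyl}-3-[2-(1,3-dioxolan-2-yl)ethyl]-4-hydroxy-3,4-dimethylcyclohexyl]prop-2-enal
Product: 25 (2Z)-2-[(2R,3S,4S)-2-{3-[(tert-butyldiphenylsilyl)oxy]propyl}-3-[2-(1,3-dioxolan-2-yl)ethyl]-4-hydroxy-3,4-dimethylcyclohexylidene]propanal
Conditions: RuHCl(CO)(PPh3)3 (5 mol%), toluene, 80 °C
Reagents that add atoms: none
Why: Metal-hydride-catalysed double-bond migration of an α-methylene carbonyl compound, in which Ru–H adds to the terminal CH2 to give a ruthenium enolate and β-hydride elimination of the C1 hydrogen gives the tetrasubstituted enal; because both events are reversible the geometry should settle on the Z isomer, which keeps the C7 methyl away from the equatorial C6 arm (allylic 1,3-strain).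

Step 16
Reactants: 25 (2Z)-2-[(2R,3S,4S)-2-{3-[(tert-butyldiphenylsilyl)oxy]propyl}-3-[2-(1,3-dioxolan-2-yl)ethyl]-4-hydroxy-3,4-dimethylcyclohexylidene]propanal
Product: 26 (1S,2S,3R,4Z)-3-{3-[(tert-butyldiphenylsilyl)oxy]propyl}-2-[2-(1,3-dioxolan-2-yl)ethyl]-4-(1-hydroxypropan-2-ylidene)-1,2-dimethylcyclohexan-1-ol
Conditions: NaBH4, CeCl3·7H2O, MeOH, −40 to 0 °C
Reagents that add atoms: none
Why: Luche 1,2-reduction gives the allylic alcohol with the alkene geometry unchanged and takes C8 out of reach of the ylide and borane used later.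

Step 17
Reactants: 26 (1S,2S,3R,4Z)-3-{3-[(tert-butyldiphenylsilyl)oxy]propyl}-2-[2-(1,3-dioxolan-2-yl)ethyl]-4-(1-hydroxypropan-2-ylidene)-1,2-dimethylcyclohexan-1-ol
Product: 27 (1S,2S,3R,4Z)-4-{1-[(tert-butyldiphenylsilyl)oxy]propan-2-ylidene}-3-{3-[(tert-butyldiphenylsilyl)oxy]propyl}-2-[2-(1,3-dioxolan-2-yl)ethyl]-1,2-dimethylcyclohexan-1-ol
Conditions: t-BuPh2SiCl, imidazole, DMF, rt
Reagents that add atoms: tert-butyldiphenylsilyl chloride, CC(C)(C)[Si](Cl)(c1ccccc1)c1ccccc1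
Why: Silylation of the primary allylic hydroxyl, the tertiary C4 hydroxyl being too hindered for this chlorosilane.

Step 18
Reactants: 27 (1S,2S,3R,4Z)-4-{1-[(tert-butyldiphenylsilyl)oxy]propan-2-ylidene}-3-{3-[(tert-butyldiphenylsilyl)oxy]propyl}-2-[2-(1,3-dioxolan-2-yl)ethyl]-1,2-dimethylcyclohexan-1-ol
Product: 29 3-[(1S,2S,5Z,6R)-5-{1-[(tert-butyldiphenylsilyl)oxy]propan-2-ylidene}-6-{3-[(tert-butyldiphenylsilyl)oxy]propyl}-1,2-dimethyl-2-[(triethylsilyl)oxy]cyclohexyl]propanal, via collidinium salt 28 (not isolated)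
Conditions: Et3SiOTf (3.5 equiv), 2,4,6-collidine, CH2Cl2, −40 to 0 °C; then H2O
Reagents that add atoms: triethylsilyl triflate, CC[Si](CC)(CC)OS(=O)(=O)C(F)(F)F; water, O
Why: The silyl triflate/pyridine base pair silylates the tertiary hydroxyl and opens the aldehyde-derived dioxolane to a collidinium salt that water hydrolyses to the aldehyde (Fujioka acetal cleavage), under basic conditions that spare the silyl ethers and the allylic system.

Step 19
Reactants: 29 3-[(1S,2S,5Z,6R)-5-{1-[(tert-butyldiphenylsilyl)oxy]propan-2-ylidene}-6-{3-[(tert-butyldiphenylsilyl)oxy]propyl}-1,2-dimethyl-2-[(triethylsilyl)oxy]cyclohexyl]propanal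
Product: 30 (2E)-5-[(1S,2S,5Z,6R)-5-{1-[(tert-butyldiphenylsilyl)oxy]propan-2-ylidene}-6-{3-[(tert-butyldiphenylsilyl)oxy]propyl}-1,2-dimethyl-2-[(triethylsilyl)oxy]cyclohexyl]-2-methylpent-2-enal
Conditions: Ph3P=C(CH3)CHO, toluene, 100 °C
Reagents that add atoms: 2-(triphenylphosphoranylidene)propanal, CC(C=O)=P(c1ccccc1)(c1ccccc1)c1ccccc1
Why: Wittig olefination with a stabilised ylide forms the C14=C15 trisubstituted alkene with E geometry under thermodynamic control.

Step 20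
Reactants: 30 (2E)-5-[(1S,2S,5Z,6R)-5-{1-[(tert-butyldiphenylsilyl)oxy]propan-2-ylidene}-6-{3-[(tert-butyldiphenylsilyl)oxy]propyl}-1,2-dimethyl-2-[(triethylsilyl)oxy]cyclohexyl]-2-methylpent-2-enal
Product: 31 the same silyl-protected ring carrying a (3E)-4-methylhexa-3,5-dien-1-yl chain on C5 (CH=CH2 in place of CH=O of 30)
Conditions: Ph3PCH3Br, KN(SiMe3)2, THF, 0 °C; then 30, −78 to 0 °C
Reagents that add atoms: methyltriphenylphosphonium bromide, C[P+](c1ccccc1)(c1ccccc1)c1ccccc1.[Br-]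
Why: Wittig methylenation of the enal gives the terminal 1,3-diene without touching the E-trisubstituted alkene.

Step 21
Reactants: 32 3-methylbut-2-enal; 33 allenylboronic acid pinacol ester
Product: 35 (4S)-2-methylhept-2-en-6-yn-4-ol, via pinacol borate 34 (not isolated)
Conditions: (S)-TRIP (5 mol%), 4 Å MS, toluene, 0 °C; then aqueous work-up
Reagents that add atoms: none
Why: Chiral phosphoric acid-catalysed propargylation of an aldehyde by an allenylboronate through a closed six-membered transition state (SE2'), in which the catalyst selects the aldehyde face and sets C21 as S.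

Step 22
Reactants: 35 (4S)-2-methylhept-2-en-6-yn-4-ol
Product: 37 (4S,6E)-7-iodo-2,6-dimethylhepta-2,6-dien-4-ol, via alkenylalane 36 (not isolated)
Conditions: Me3Al, Cp2ZrCl2 (25 mol%), H2O (1 equiv), CH2Cl2, −20 °C; then iodine, THF, −30 to 0 °C
Reagents that add atoms: trimethylaluminium, C[Al](C)C; iodine, [I][I]
Why: Negishi zirconium-catalysed carboalumination adds methyl and aluminium syn across the terminal alkyne with methyl on the internal carbon, and iodinolysis with retention gives the E-iodoalkene that fixes the C18=C19 geometry.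

Step 23
Reactants: 37 (4S,6E)-7-iodo-2,6-dimethylhepta-2,6-dien-4-ol
Product: 38 (1S,3E)-1-[(2R)-3,3-dimethyloxiran-2-yl]-4-iodo-3-methylbut-3-en-1-ol
Conditions: mCPBA, NaHCO3, CH2Cl2, 0 °C
Reagents that add atoms: 3-chloroperoxybenzoic acid, OOC(=O)c1cccc(Cl)c1
Why: Hydroxyl-directed peracid epoxidation (Henbest), in which allylic 1,3-strain with the cis methyl holds the carbinol hydrogen in the alkene plane so that oxygen is delivered syn to the hydroxyl to give the threo (21S,22R) epoxy alcohol, the iodoalkene being too electron-poor to compete.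

Step 24
Reactants: 31 diene (product of step 20); 38 (1S,3E)-1-[(2R)-3,3-dimethyloxiran-2-yl]-4-iodo-3-methylbut-3-en-1-ol
Product: 40 the 4-O-triethylsilyl 8-O-,11-O-bis(tert-butyldiphenylsilyl) ether of tetraol 41, via alkylborane 39 (not isolated)
Conditions: 31, 9-BBN, THF, 0 °C to rt; then 38, Pd(dppf)Cl2 (10 mol%), AsPh3, Cs2CO3, DMF/H2O, rt
Reagents that add atoms: none
Why: B-alkyl Suzuki–Miyaura coupling, in which 9-BBN adds to the terminal carbon of the diene to give a homoallylic borane that couples with the alkenyl iodide with retention of both alkene geometries under mild aqueous base tolerated by the epoxy alcohol.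

Step 25
Reactants: 40 fully silylated coupling product
Product: 41 (1S,2S,3R,4Z)-2-[(3E,7E,10S)-10-[(2R)-3,3-dimethyloxiran-2-yl]-10-hydroxy-4,8-dimethyldeca-3,7-dien-1-yl]-4-(1-hydroxypropan-2-ylidene)-3-(3-hydroxypropyl)-1,2-dimethylcyclohexan-1-ol
Conditions: Bu4NF, THF, rt to 40 °C
Reagents that add atoms: none
Why: Global fluoride desilylation removes the two primary TBDPS ethers and the tertiary TES ether at a stage where no base-sensitive enal is present and the trisubstituted oxirane is stable.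

Step 26
Reactants: 41 tetraol
Product: 42 CNP0161066.1, (2Z)-2-[(2R,3S,4S)-3-[(3E,7E,10S)-10-[(2R)-3,3-dimethyloxiran-2-yl]-10-hydroxy-4,8-dimethyldeca-3,7-dien-1-yl]-4-hydroxy-2-(3-hydroxypropyl)-3,4-dimethylcyclohexylidene]propanal
Conditions: MnO2, CH2Cl2, rt
Reagents that add atoms: none
Why: MnO2 oxidises only the allylic primary hydroxyl (C8) of the tetraol to the enal, under neutral conditions that should preserve the alkene geometry, the oxirane and the other three hydroxyls.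

Compound list

1 | (S)-(+)-carvone | CC(=C)[C@H]1CC=C(C)C(=O)C1 | starting material
2 | (1S,4S,6S)-1-methyl-4-(prop-1-en-2-yl)-7-oxabicyclo[4.1.0]heptan-2-one (oxirane trans to isopropenyl) | CC(=C)[C@H]1C[C@@H]2O[C@]2(C)C(=O)C1 | intermediate
3 | (1S,2R,4S)-1-methyl-4-(prop-1-en-2-yl)cyclohexane-1,2-diol | CC(=C)[C@H]1CC[C@](C)(O)[C@H](O)C1 | intermediate
4 | (2S,5S)-2-hydroxy-2-methyl-5-(prop-1-en-2-yl)cyclohexan-1-one | CC(=C)[C@H]1CC[C@](C)(O)C(=O)C1 | intermediate
5 | (2S,5S)-2-methyl-5-(prop-1-en-2-yl)-2-[(triethylsilyl)oxy]cyclohexan-1-one | CC(=C)[C@H]1CC[C@](C)(O[Si](CC)(CC)CC)C(=O)C1 | intermediate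
6 | allyl bromide | C=CCBr | starting material
7 | lithium (3S,6S)-6-methyl-3-(prop-1-en-2-yl)-6-[(triethylsilyl)oxy]cyclohex-1-en-1-olate (not isolated) | CC(=C)[C@H]1CC[C@](C)(O[Si](CC)(CC)CC)C([O-])=C1.[Li+] | intermediate
8 | (2S,5S,6R)-2-methyl-6-(prop-2-en-1-yl)-5-(prop-1-en-2-yl)-2-[(triethylsilyl)oxy]cyclohexan-1-one | CC(=C)[C@H]1CC[C@](C)(O[Si](CC)(CC)CC)C(=O)[C@@H]1CC=C | intermediate
9 | potassium (3R,6S)-6-methyl-2-(prop-2-en-1-yl)-3-(prop-1-en-2-yl)-6-[(triethylsilyl)oxy]cyclohex-1-en-1-olate (not isolated) | CC(=C)[C@H]1CC[C@](C)(O[Si](CC)(CC)CC)C([O-])=C1CC=C.[K+] | intermediate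
10 | (3R,6S)-6-methyl-2-(prop-2-en-1-yl)-3-(prop-1-en-2-yl)-6-[(triethylsilyl)oxy]cyclohex-1-en-1-yl trifluoromethanesulfonate | CC(=C)[C@H]1CC[C@](C)(O[Si](CC)(CC)CC)C(OS(=O)(=O)C(F)(F)F)=C1CC=C | intermediate
11 | 2-(2-bromoethyl)-1,3-dioxolane | BrCCC1OCCO1 | starting material
12 | [2-(1,3-dioxolan-2-yl)ethyl]magnesium bromide (not isolated) | Br[Mg]CCC1OCCO1 | intermediate
13 | 2-{2-[(3R,6S)-6-methyl-2-(prop-2-en-1-yl)-3-(prop-1-en-2-yl)-6-[(triethylsilyl)oxy]cyclohex-1-en-1-yl]ethyl}-1,3-dioxolane | CC(=C)[C@H]1CC[C@](C)(O[Si](CC)(CC)CC)C(CCC2OCCO2)=C1CC=C | intermediate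
14 | bis(3-methylbutan-2-yl)borane adduct of 13 at the allyl terminus, boron on C11 (not isolated) | CC(=C)[C@H]1CC[C@](C)(O[Si](CC)(CC)CC)C(CCC2OCCO2)=C1CCCB(C(C)C(C)C)C(C)C(C)C | intermediate
15 | 3-[(3S,6R)-2-[2-(1,3-dioxolan-2-yl)ethyl]-3-methyl-6-(prop-1-en-2-yl)-3-[(triethylsilyl)oxy]cyclohex-1-en-1-yl]propan-1-ol | CC(=C)[C@H]1CC[C@](C)(O[Si](CC)(CC)CC)C(CCC2OCCO2)=C1CCCO | intermediate
16 | (1S,4R)-2-[2-(1,3-dioxolan-2-yl)ethyl]-3-(3-hydroxypropyl)-1-methyl-4-(prop-1-en-2-yl)cyclohex-2-en-1-ol | CC(=C)[C@H]1CC[C@](C)(O)C(CCC2OCCO2)=C1CCCO | intermediate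
17 | (bromomethyl)chlorodimethylsilane | C[Si](C)(Cl)CBr | starting material
18 | (1S,4R)-3-{3-[(tert-butyldimethylsilyl)oxy]propyl}-2-[2-(1,3-dioxolan-2-yl)ethyl]-1-methyl-4-(prop-1-en-2-yl)cyclohex-2-en-1-ol (not isolated) | CC(=C)[C@H]1CC[C@](C)(O)C(CCC2OCCO2)=C1CCCO[Si](C)(C)C(C)(C)C | intermediate
19 | (bromomethyl){[(1S,4R)-3-{3-[(tert-butyldimethylsilyl)oxy]propyl}-2-[2-(1,3-dioxolan-2-yl)ethyl]-1-methyl-4-(prop-1-en-2-yl)cyclohex-2-en-1-yl]oxy}dimethylsilane (key-step precursor) | CC(=C)[C@H]1CC[C@](C)(O[Si](C)(C)CBr)C(CCC2OCCO2)=C1CCCO[Si](C)(C)C(C)(C)C | intermediate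
20 | tert-butyl{3-[(3aR,4R,5S,7aS)-3a-[2-(1,3-dioxolan-2-yl)ethyl]-2,2,7a-trimethyl-5-(prop-1-en-2-yl)octahydro-1,2-benzoxasilol-4-yl]propoxy}dimethylsilane (cis-fused oxasilolane) | CC(=C)[C@H]1CC[C@]2(C)O[Si](C)(C)C[C@]2(CCC3OCCO3)[C@@H]1CCCO[Si](C)(C)C(C)(C)C | intermediate
21 | (1S,2S,3R,4S)-2-[2-(1,3-dioxolan-2-yl)ethyl]-3-(3-hydroxypropyl)-1,2-dimethyl-4-(prop-1-en-2-yl)cyclohexan-1-ol | CC(=C)[C@H]1CC[C@](C)(O)[C@@](C)(CCC2OCCO2)[C@@H]1CCCO | intermediate
22 | (1S,2S,3R,4S)-3-{3-[(tert-butyldiphenylsilyl)oxy]propyl}-2-[2-(1,3-dioxolan-2-yl)ethyl]-1,2-dimethyl-4-(prop-1-en-2-yl)cyclohexan-1-ol | CC(=C)[C@H]1CC[C@](C)(O)[C@@](C)(CCC2OCCO2)[C@@H]1CCCO[Si](c3ccccc3)(c4ccccc4)C(C)(C)C | intermediate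
23 | (1S,2S,3R,4S)-3-{3-[(tert-butyldiphenylsilyl)oxy]propyl}-2-[2-(1,3-dioxolan-2-yl)ethyl]-4-(3-hydroxyprop-1-en-2-yl)-1,2-dimethylcyclohexan-1-ol (not isolated) | C=C(CO)[C@H]1CC[C@](C)(O)[C@@](C)(CCC2OCCO2)[C@@H]1CCCO[Si](c3ccccc3)(c4ccccc4)C(C)(C)C | intermediate
24 | 2-[(1S,2R,3S,4S)-2-{3-[(tert-butyldiphenylsilyl)oxy]propyl}-3-[2-(1,3-dioxolan-2-yl)ethyl]-4-hydroxy-3,4-dimethylcyclohexyl]prop-2-enal | C=C(C=O)[C@H]1CC[C@](C)(O)[C@@](C)(CCC2OCCO2)[C@@H]1CCCO[Si](c3ccccc3)(c4ccccc4)C(C)(C)C | intermediate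
25 | (2Z)-2-[(2R,3S,4S)-2-{3-[(tert-butyldiphenylsilyl)oxy]propyl}-3-[2-(1,3-dioxolan-2-yl)ethyl]-4-hydroxy-3,4-dimethylcyclohexylidene]propanal | C/C(C=O)=C1\CC[C@](C)(O)[C@@](C)(CCC2OCCO2)[C@@H]1CCCO[Si](c3ccccc3)(c4ccccc4)C(C)(C)C | intermediate
26 | (1S,2S,3R,4Z)-3-{3-[(tert-butyldiphenylsilyl)oxy]propyl}-2-[2-(1,3-dioxolan-2-yl)ethyl]-4-(1-hydroxypropan-2-ylidene)-1,2-dimethylcyclohexan-1-ol | C/C(CO)=C1\CC[C@](C)(O)[C@@](C)(CCC2OCCO2)[C@@H]1CCCO[Si](c3ccccc3)(c4ccccc4)C(C)(C)C | intermediate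
27 | (1S,2S,3R,4Z)-4-{1-[(tert-butyldiphenylsilyl)oxy]propan-2-ylidene}-3-{3-[(tert-butyldiphenylsilyl)oxy]propyl}-2-[2-(1,3-dioxolan-2-yl)ethyl]-1,2-dimethylcyclohexan-1-ol | C/C(CO[Si](c5ccccc5)(c6ccccc6)C(C)(C)C)=C1\CC[C@](C)(O)[C@@](C)(CCC2OCCO2)[C@@H]1CCCO[Si](c3ccccc3)(c4ccccc4)C(C)(C)C | intermediate
28 | N-(C14)-2,4,6-collidinium triflate from opening of the dioxolane of 27, with C14 also bearing O-CH2CH2-OSiEt3 and C4 silylated as its triethylsilyl ether; C14 epimers (not isolated) | C/C(CO[Si](c5ccccc5)(c6ccccc6)C(C)(C)C)=C1\CC[C@](C)(O[Si](CC)(CC)CC)[C@@](C)(CCC(OCCO[Si](CC)(CC)CC)[n+]2c(C)cc(C)cc2C)[C@@H]1CCCO[Si](c3ccccc3)(c4ccccc4)C(C)(C)C.[O-]S(=O)(=O)C(F)(F)F | intermediate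
29 | 3-[(1S,2S,5Z,6R)-5-{1-[(tert-butyldiphenylsilyl)oxy]propan-2-ylidene}-6-{3-[(tert-butyldiphenylsilyl)oxy]propyl}-1,2-dimethyl-2-[(triethylsilyl)oxy]cyclohexyl]propanal | C/C(CO[Si](c5ccccc5)(c6ccccc6)C(C)(C)C)=C1\CC[C@](C)(O[Si](CC)(CC)CC)[C@@](C)(CCC=O)[C@@H]1CCCO[Si](c3ccccc3)(c4ccccc4)C(C)(C)C | intermediate
30 | (2E)-5-[(1S,2S,5Z,6R)-5-{1-[(tert-butyldiphenylsilyl)oxy]propan-2-ylidene}-6-{3-[(tert-butyldiphenylsilyl)oxy]propyl}-1,2-dimethyl-2-[(triethylsilyl)oxy]cyclohexyl]-2-methylpent-2-enal | C/C(CO[Si](c5ccccc5)(c6ccccc6)C(C)(C)C)=C1\CC[C@](C)(O[Si](CC)(CC)CC)[C@@](C)(CC/C=C(\C)C=O)[C@@H]1CCCO[Si](c3ccccc3)(c4ccccc4)C(C)(C)C | intermediate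
31 | diene: ring of 30 (C4 OSiEt3; C8 and C11 OSiPh2tBu; 1(7)Z; 4S,5S,6R) carrying (3E)-4-methylhexa-3,5-dien-1-yl on C5 | C/C(CO[Si](c5ccccc5)(c6ccccc6)C(C)(C)C)=C1\CC[C@](C)(O[Si](CC)(CC)CC)[C@@](C)(CC/C=C(\C)C=C)[C@@H]1CCCO[Si](c3ccccc3)(c4ccccc4)C(C)(C)C | intermediate
32 | 3-methylbut-2-enal | CC(C)=CC=O | starting material
33 | allenylboronic acid pinacol ester, 4,4,5,5-tetramethyl-2-(propa-1,2-dien-1-yl)-1,3,2-dioxaborolane | C=C=CB1OC(C)(C)C(C)(C)O1 | starting material
34 | pinacol borate of (4S)-2-methylhept-2-en-6-yn-4-ol (not isolated) | CC(C)=C[C@@H](OB1OC(C)(C)C(C)(C)O1)CC#C | intermediate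
35 | (4S)-2-methylhept-2-en-6-yn-4-ol | CC(C)=C[C@@H](O)CC#C | intermediate
36 | (E)-alkenyl(dimethyl)alane of 35 with the hydroxyl as its dimethylaluminium alkoxide (not isolated) | CC(C)=C[C@@H](O[Al](C)C)C/C(C)=C/[Al](C)C | intermediate
37 | (4S,6E)-7-iodo-2,6-dimethylhepta-2,6-dien-4-ol | CC(C)=C[C@@H](O)C/C(C)=C/I | intermediate
38 | (1S,3E)-1-[(2R)-3,3-dimethyloxiran-2-yl]-4-iodo-3-methylbut-3-en-1-ol | I/C=C(\C)C[C@H](O)[C@H]1OC1(C)C | intermediate
39 | B-alkyl-9-BBN from 31: 9-borabicyclo[3.3.1]nonan-9-yl on C17 of the (3E)-3-methylhex-3-en-1-yl chain (not isolated) | C/C(CO[Si](c5ccccc5)(c6ccccc6)C(C)(C)C)=C1\CC[C@](C)(O[Si](CC)(CC)CC)[C@@](C)(CC/C=C(\C)CCB7C8CCCC7CCC8)[C@@H]1CCCO[Si](c3ccccc3)(c4ccccc4)C(C)(C)C | intermediate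
40 | 4-O-triethylsilyl 8-O-,11-O-bis(tert-butyldiphenylsilyl) ether of tetraol 41 (21-OH free; 21S,22R; 14E,18E) | C/C(CO[Si](c5ccccc5)(c6ccccc6)C(C)(C)C)=C1\CC[C@](C)(O[Si](CC)(CC)CC)[C@@](C)(CC/C=C(\C)CC/C=C(\C)C[C@H](O)[C@H]2OC2(C)C)[C@@H]1CCCO[Si](c3ccccc3)(c4ccccc4)C(C)(C)C | intermediate
41 | (1S,2S,3R,4Z)-2-[(3E,7E,10S)-10-[(2R)-3,3-dimethyloxiran-2-yl]-10-hydroxy-4,8-dimethyldeca-3,7-dien-1-yl]-4-(1-hydroxypropan-2-ylidene)-3-(3-hydroxypropyl)-1,2-dimethylcyclohexan-1-ol | C/C(CO)=C1\CC[C@](C)(O)[C@@](C)(CC/C=C(\C)CC/C=C(\C)C[C@H](O)[C@H]2OC2(C)C)[C@@H]1CCCO | intermediate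
42 | CNP0161066.1, (2Z)-2-[(2R,3S,4S)-3-[(3E,7E,10S)-10-[(2R)-3,3-dimethyloxiran-2-yl]-10-hydroxy-4,8-dimethyldeca-3,7-dien-1-yl]-4-hydroxy-2-(3-hydroxypropyl)-3,4-dimethylcyclohexylidene]propanal | C/C(C=O)=C1\CC[C@](C)(O)[C@@](C)(CC/C=C(\C)CC/C=C(\C)C[C@H](O)[C@H]2OC2(C)C)[C@@H]1CCCO | target

Total step count: 26. Longest linear sequence: 23 (steps 1–20 and 24–26; steps 21–23 make the side-chain fragment).

Steps most likely to fail

1. Step 15 (double-bond migration). The hydride shuttle may stall at 24, the metal may decarbonylate the aldehyde, or the ratio of geometric isomers at C1=C7 may be unfavourable. The fallback replaces the migration by reduction, halogenation and elimination; it sets out from 24 and comes back at 25. Conjugate reduction of 24 with [(Ph3P)CuH]6 in wet benzene should give the saturated aldehyde 2-[(1S,2R,3S,4S)-2-{3-[(tert-butyldiphenylsilyl)oxy]propyl}-3-[2-(1,3-dioxolan-2-yl)ethyl]-4-hydroxy-3,4-dimethylcyclohexyl]propanal F1 as a mixture of C7 epimers. α-Bromination with 5,5-dibromo-2,2-dimethyl-1,3-dioxane-4,6-dione in Et2O at rt should then give the tertiary α-bromo aldehyde F2. Dehydrobromination with LiBr and Li2CO3 in DMF at 110 °C follows the Zaitsev rule toward the ring methine and allows bromide-mediated equilibration of the geometry, so it should deliver 25.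

2. Step 11 (key step). The silylmethyl radical may be reduced, or the labile Si–O tether lost, before the ring closes at the fully substituted C5. The fallback exchanges the one-carbon silicon tether for a two-carbon acetal tether (Ueno–Stork cyclization) whose extra carbon is excised afterwards; it sets out from 16 and comes back at 22, so that steps 10–13 are bypassed. Selective silylation of the primary hydroxyl of 16 (t-BuPh2SiCl, imidazole) gives the mono-TBDPS ether F3. NBS and ethyl vinyl ether in CH2Cl2 convert its tertiary hydroxyl into the mixed bromoacetal F4. Bu3SnH and AIBN in benzene close the cis-fused 2-ethoxytetrahydrofuran F5 by the same 5-exo attack on C5, with hydrogen transfer to C6. Mild acid (PPTS, wet acetone, rt), which spares the dioxolane, gives the lactol F6. Stoichiometric RhCl(PPh3)3 in toluene at 110 °C then decarbonylates its open hydroxy aldehyde form (Tsuji–Wilkinson decarbonylation) to the C5 methyl compound 22.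

3. Step 14 (allylic oxidation). The ene step may attack the C1 methine instead of the methyl group, or over-oxidise. The fallback introduces the oxygen by epoxidation and base-induced isomerisation; it sets out from 22 and comes back at 23, which is oxidised with MnO2 to 24 as in step 14. mCPBA (NaHCO3, CH2Cl2, 0 °C) epoxidises the isopropenyl group, the only alkene present, to the oxirane F7 as both C7 epimers. Et2Al(tmp), made from lithium 2,2,6,6-tetramethylpiperidide and Et2AlCl in toluene at 0 °C, removes a methyl proton syn to the oxirane and opens it to the 2-substituted allylic alcohol 23.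

Further compounds

F1 | step 15 | 2-[(1S,2R,3S,4S)-2-{3-[(tert-butyldiphenylsilyl)oxy]propyl}-3-[2-(1,3-dioxolan-2-yl)ethyl]-4-hydroxy-3,4-dimethylcyclohexyl]propanal (C7 epimers) | CC(C=O)[C@H]1CC[C@](C)(O)[C@@](C)(CCC2OCCO2)[C@@H]1CCCO[Si](c3ccccc3)(c4ccccc4)C(C)(C)C
F2 | step 15 | 2-bromo-2-[(1S,2R,3S,4S)-2-{3-[(tert-butyldiphenylsilyl)oxy]propyl}-3-[2-(1,3-dioxolan-2-yl)ethyl]-4-hydroxy-3,4-dimethylcyclohexyl]propanal (C7 epimers) | CC(Br)(C=O)[C@H]1CC[C@](C)(O)[C@@](C)(CCC2OCCO2)[C@@H]1CCCO[Si](c3ccccc3)(c4ccccc4)C(C)(C)C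
F3 | step 11 | (1S,4R)-3-{3-[(tert-butyldiphenylsilyl)oxy]propyl}-2-[2-(1,3-dioxolan-2-yl)ethyl]-1-methyl-4-(prop-1-en-2-yl)cyclohex-2-en-1-ol | CC(=C)[C@H]1CC[C@](C)(O)C(CCC2OCCO2)=C1CCCO[Si](c3ccccc3)(c4ccccc4)C(C)(C)C
F4 | step 11 | 2-bromo-1-ethoxyethyl ether of F3 at the tertiary hydroxyl (acetal epimers) | CC(=C)[C@H]1CC[C@](C)(OC(CBr)OCC)C(CCC2OCCO2)=C1CCCO[Si](c3ccccc3)(c4ccccc4)C(C)(C)C
F5 | step 11 | cis-fused 2-ethoxytetrahydrofuran spanning C4–O and C5 (acetal epimers; C5 and C6 as in 20) | CC(=C)[C@H]1CC[C@]2(C)OC(OCC)C[C@]2(CCC3OCCO3)[C@@H]1CCCO[Si](c4ccccc4)(c5ccccc5)C(C)(C)C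
F6 | step 11 | lactol from hydrolysis of F5 (anomers) | CC(=C)[C@H]1CC[C@]2(C)OC(O)C[C@]2(CCC3OCCO3)[C@@H]1CCCO[Si](c4ccccc4)(c5ccccc5)C(C)(C)C
F7 | step 14 | 2-methyloxiran-2-yl compound from epoxidation of the isopropenyl group of 22 (C7 epimers) | CC5(CO5)[C@H]1CC[C@](C)(O)[C@@](C)(CCC2OCCO2)[C@@H]1CCCO[Si](c3ccccc3)(c4ccccc4)C(C)(C)C
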